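The C5'–C6' bond of ring B is made last. Ring A is numbered C1 (butanoyl), C2 (OH), C3 (Me), C4 (OH), C5 (bridge), C6 (OH); ring B is numbered C1' (bridge), C2', C3' (CMe2), C4', C5' (acetyl), C6'. The acyl-level carbon C6' can reach O4, so O4, C4, C5, the bridge CH2, C1' and C6' are tied into a six-membered dihydrocoumarin lactone. The precursor is this lactone of O2,O6-dibenzylated ring A, with the open C2'–C5' triketone chain on C1'. One base-induced Dieckmann acyl transfer closes ring B, opens the temporary lactone and frees O4–H, so the bridge is never formed between two separate rings.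

Key step: step 6

Remarks on the chemistry: the target has no stereocentre. Compounds 14, 15 and 16 are drawn in one tautomeric form and should exist as enol mixtures. Compound 14 is racemic at C3 of the chromanone (C1'), a centre that becomes sp2 in step 6. The lactone series carries an enolisable butanoyl group and, from 14 on, an acidic C1'–H; steps 5 and 6 therefore use non-nucleophilic bases in excess and an acidic quench.

Step 1
Reactants: 1 2-methylphloroglucinol; 2 butanoyl chloride
Product: 3 1-(2,4,6-trihydroxy-3-methylphenyl)butan-1-one
Conditions: AlCl3 (3.5 equiv), PhNO2, rt → 60 °C; ice/aq. HCl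
Reagents that add atoms: none
Why: Friedel–Crafts C-acylation of the electron-rich triol at one of its two equivalent free ring positions; the first acyl group deactivates the ring against a second acylation.

Step 2
Reactants: 3 1-(2,4,6-trihydroxy-3-methylphenyl)butan-1-one; 4 Meldrum's acid (2,2-dimethyl-1,3-dioxane-4,6-dione)
Product: 7 6-butanoyl-5,7-dihydroxy-8-methyl-3,4-dihydro-2H-chromen-2-one, via Meldrum's acid adduct 5 (not isolated), via lactone carboxylic acid 6 (not isolated)
Conditions: 4 (1.5 equiv), paraformaldehyde (1.1 equiv, added last in portions), pyridine, rt then 90 °C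
Reagents that add atoms: formaldehyde (from paraformaldehyde), C=O
Why: Knoevenagel condensation of formaldehyde with Meldrum's acid gives a methylene acceptor to which the only free ring carbon of 3 adds (Friedel–Crafts-type Michael addition), the unchelated phenol para to the butanoyl group then opens the dioxanedione with loss of acetone, and the resulting malonic half-acid decarboxylates in hot pyridine.

Step 3
Reactants: 7 6-butanoyl-5,7-dihydroxy-8-methyl-3,4-dihydro-2H-chromen-2-one
Product: 8 5,7-bis(benzyloxy)-6-butanoyl-8-methyl-3,4-dihydro-2H-chromen-2-one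
Conditions: BnBr (2.5 equiv), K2CO3 (3 equiv, anhydrous), MeCN, 60 °C
Reagents that add atoms: benzyl bromide, BrCc1ccccc1
Why: Williamson etherification of the two remaining phenols; anhydrous carbonate should leave the aryl lactone closed and cannot enolise either carbonyl group, and gentle warming drives alkylation of the hydrogen-bonded hydroxyl.

Step 4
Reactants: 9 dimethylmalonyl dichloride; 10 isopropenyl acetate
Product: 12 3,3,6-trimethyl-2H-pyran-2,4(3H)-dione, via diketo acid chloride 11 (not isolated)
Conditions: AlCl3 (2.2 equiv), CH2Cl2, 0 °C → rt, slow addition of 10; ice/1 M HCl; distillation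
Reagents that add atoms: none
Why: Lewis acid-mediated C-acylation of the enol acetate (Friedel–Crafts-type acylation of an enol ester, releasing acetyl chloride) gives the 1,3-diketone, whose enol oxygen then closes the six-membered enol lactone on the second, non-enolisable acid chloride.

Step 5
Reactants: 8 5,7-bis(benzyloxy)-6-butanoyl-8-methyl-3,4-dihydro-2H-chromen-2-one; 12 3,3,6-trimethyl-2H-pyran-2,4(3H)-dione
Product: 14 5,7-bis(benzyloxy)-6-butanoyl-3-(2,2-dimethyl-3,5-dioxohexanoyl)-8-methyl-3,4-dihydro-2H-chromen-2-one (racemic), via lithium enolate 13 (not isolated)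
Conditions: LiN(SiMe3)2 (2.1 equiv), THF, −78 °C; then 12 (1.2 equiv), −78 → −40 °C; AcOH, −78 °C
Reagents that add atoms: none
Why: Crossed Claisen acylation in the manner of a Fujimoto–Belleau enol lactone opening: the α-CH2 of the aryl δ-lactone should be the most acidic C–H (the butanoyl carbonyl is twisted between two ortho benzyloxy groups), its lithium enolate attacks the enol ester carbonyl C2 of 12, the pyran ring opens to the 1,3-diketone enolate, and the second equivalent of base takes up the new β-keto lactone proton; the new stereocentre is formed racemic and disappears in step 6.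

Step 6
Reactants: 14 5,7-bis(benzyloxy)-6-butanoyl-3-(2,2-dimethyl-3,5-dioxohexanoyl)-8-methyl-3,4-dihydro-2H-chromen-2-one
Product: 15 2-acetyl-4-{[2,4-bis(benzyloxy)-3-butanoyl-6-hydroxy-5-methylphenyl]methyl}-3,5-dihydroxy-6,6-dimethylcyclohexa-2,4-dien-1-one
Conditions: DBU (3 equiv), MeCN, 0 °C → rt; cold 1 M HCl
Reagents that add atoms: none
Why: DBU ionises C5', the carbon between the C4' ketone and the acetyl group, and this carbon adds to the still neutral lactone carbonyl C6'; collapse of the tetrahedral intermediate expels the C4 phenoxide, so ring B closes and the temporary lactone opens in one event (should C1' be ionised instead, E1cB loss of the phenoxide gives an acylketene at C6' that C5' traps to make the same bond). The closest known reaction type is the Dieckmann (intramolecular Claisen) cyclisation of 3,5,7-triketo esters to 2-acylcyclohexane-1,3,5-triones. Ring B closes in a 6-(enolexo)-exo-trig mode. No stereocentre is created, and the C1' centre of 14 becomes an enol carbon. The step needs C- over O-acylation and Claisen over aldol closure: an enol lactone formed through the C4' oxygen can revert through the tethered phenoxide, the diketone held as its enolate is no aldol acceptor, and the strongly acidic acyl triketone anion of ring B is the thermodynamic sink. The non-nucleophilic amidine spares the non-enolisable C2'–CMe2–C4' diketone from retro-Claisen cleavage, and the cold acidic quench limits base-induced cleavage of the CH2 bridge.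

Step 7
Reactants: 15 2-acetyl-4-{[2,4-bis(benzyloxy)-3-butanoyl-6-hydroxy-5-methylphenyl]methyl}-3,5-dihydroxy-6,6-dimethylcyclohexa-2,4-dien-1-one
Product: 16 2-acetyl-4-[(3-butanoyl-2,4,6-trihydroxy-5-methylphenyl)methyl]-3,5-dihydroxy-6,6-dimethylcyclohexa-2,4-dien-1-one
Conditions: H2 (1 atm), 10% Pd/C, EtOAc, rt
Reagents that add atoms: none
Why: Hydrogenolysis of the two aryl benzyl ethers over palladium on carbon under neutral conditions should leave the enolised triketone, the aryl ketone and the base-sensitive CH2 bridge untouched.

Compound list

1 | 2-methylphloroglucinol (2-methylbenzene-1,3,5-triol) | Cc1c(O)cc(O)cc1O | starting material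
2 | butanoyl chloride | CCCC(=O)Cl | starting material
3 | 1-(2,4,6-trihydroxy-3-methylphenyl)butan-1-one | CCCC(=O)c1c(O)cc(O)c(C)c1O | intermediate
4 | Meldrum's acid (2,2-dimethyl-1,3-dioxane-4,6-dione) | CC1(C)OC(=O)CC(=O)O1 | starting material
5 | 5-[(3-butanoyl-2,4,6-trihydroxy-5-methylphenyl)methyl]-2,2-dimethyl-1,3-dioxane-4,6-dione | CCCC(=O)c1c(O)c(C)c(O)c(CC2C(=O)OC(C)(C)OC2=O)c1O | intermediate (not isolated)
6 | 6-butanoyl-5,7-dihydroxy-8-methyl-2-oxo-3,4-dihydro-2H-chromene-3-carboxylic acid (racemic) | CCCC(=O)c1c(O)c(C)c2OC(=O)C(C(=O)O)Cc2c1O | intermediate (not isolated)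
7 | 6-butanoyl-5,7-dihydroxy-8-methyl-3,4-dihydro-2H-chromen-2-one | CCCC(=O)c1c(O)c(C)c2OC(=O)CCc2c1O | intermediate
8 | 5,7-bis(benzyloxy)-6-butanoyl-8-methyl-3,4-dihydro-2H-chromen-2-one | CCCC(=O)c1c(OCc3ccccc3)c(C)c2OC(=O)CCc2c1OCc1ccccc1 | intermediate
9 | dimethylmalonyl dichloride (2,2-dimethylpropanedioyl dichloride) | CC(C)(C(=O)Cl)C(=O)Cl | starting material
10 | isopropenyl acetate (prop-1-en-2-yl acetate) | CC(=C)OC(C)=O | starting material
11 | 2,2-dimethyl-3,5-dioxohexanoyl chloride | CC(=O)CC(=O)C(C)(C)C(=O)Cl | intermediate (not isolated)
12 | 3,3,6-trimethyl-2H-pyran-2,4(3H)-dione | CC1=CC(=O)C(C)(C)C(=O)O1 | intermediate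
13 | lithium enolate of 8 (lithium 5,7-bis(benzyloxy)-6-butanoyl-8-methyl-4H-chromen-2-olate) | [Li+].CCCC(=O)c1c(OCc3ccccc3)c(C)c2OC([O-])=CCc2c1OCc1ccccc1 | intermediate (not isolated)
14 | 5,7-bis(benzyloxy)-6-butanoyl-3-(2,2-dimethyl-3,5-dioxohexanoyl)-8-methyl-3,4-dihydro-2H-chromen-2-one (racemic) | CCCC(=O)c1c(OCc3ccccc3)c(C)c2OC(=O)C(C(=O)C(C)(C)C(=O)CC(C)=O)Cc2c1OCc1ccccc1 | intermediate (key-step precursor)
15 | 2-acetyl-4-{[2,4-bis(benzyloxy)-3-butanoyl-6-hydroxy-5-methylphenyl]methyl}-3,5-dihydroxy-6,6-dimethylcyclohexa-2,4-dien-1-one | CCCC(=O)c1c(OCc2ccccc2)c(C)c(O)c(CC2=C(O)C(C)(C)C(=O)C(C(C)=O)=C2O)c1OCc1ccccc1 | intermediate (key-step product)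
16 | 2-acetyl-4-[(3-butanoyl-2,4,6-trihydroxy-5-methylphenyl)methyl]-3,5-dihydroxy-6,6-dimethylcyclohexa-2,4-dien-1-one | CCCC(=O)c1c(O)c(C)c(O)c(CC2=C(O)C(C)(C)C(=O)C(C(C)=O)=C2O)c1O | target

Total step count: 7. Longest linear sequence: 6 steps (steps 1, 2, 3, 5, 6, 7); step 4 is a one-step side branch.

Steps most likely to fail

Step 5. Three processes could spoil it. Deprotonation may occur at the butanoyl α-carbon as well as at the lactone. The enolate may be quenched by proton transfer from the acidic 6-methyl group of 12 instead of adding to its C2 carbonyl. The released diketone enolate may begin the ring closure before the quench. The fallback sets out from 7 and uses no protecting groups. With LiN(SiMe3)2 (4.2 equiv, THF, −78 °C) both phenols are ionised first, which turns the butanoyl carbonyl into a doubly vinylogous carboxylate that should no longer enolise. The next equivalent forms the lactone enolate, and acylation with 12 as in step 5 should give 6-butanoyl-3-(2,2-dimethyl-3,5-dioxohexanoyl)-5,7-dihydroxy-8-methyl-3,4-dihydro-2H-chromen-2-one F1. Treating F1 with DBU in MeCN as in step 6, followed by acidification, should close ring B and open the lactone. The fallback comes back to the route at 16, and benzylation and hydrogenolysis drop out.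

Step 6. The base may remove C1'–H in place of C5'–H, which deactivates the lactone carbonyl and opens an aldol-type closure of C1' onto the acetyl carbonyl. Acylation through the C4' oxygen may give an enol lactone that fails to revert. Prolonged exposure to base may cleave the CH2 bridge of 15 through an ortho-quinone methide and scramble the two rings. The fallback is the classical convergent methylene coupling and sets out from 3. Commercial 2,4,6-trihydroxyacetophenone is geminally C-methylated (MeI, NaOMe, MeOH) to 2-acetyl-3,5-dihydroxy-6,6-dimethylcyclohexa-2,4-dien-1-one F2. Compounds 3 and F2 are then joined with aqueous formaldehyde in dilute aqueous KOH at 0 °C → rt. The mixed CH2-bridged product would have to be separated from the two symmetrical dimers that this statistical coupling also forms. The fallback comes back to the route at 16.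

Step 2. Formaldehyde may link two molecules of 3 into a methylene-bis dimer before the Meldrum's acid-derived acceptor is intercepted. Lactonisation may also go partly through O6; that isomer would still converge on 16 through the same later steps, with the benzyl groups on O2 and O4. The fallback sets out from 3 and separates the two C–C bond formations. Aminomethylation with dimethylmethyleneiminium iodide (CH2=NMe2+ I−, MeCN, 0 °C) should give the Mannich base 1-{3-[(dimethylamino)methyl]-2,4,6-trihydroxy-5-methylphenyl}butan-1-one F3. Heating F3 with 4 (toluene, 100 °C) expels dimethylamine to give an ortho-quinone methide, which Meldrum's acid traps; lactonisation and decarboxylation follow. The fallback comes back to the route at 7.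

Further compounds

F1 | step 5 | 6-butanoyl-3-(2,2-dimethyl-3,5-dioxohexanoyl)-5,7-dihydroxy-8-methyl-3,4-dihydro-2H-chromen-2-one | CCCC(=O)c1c(O)c(C)c2OC(=O)C(C(=O)C(C)(C)C(=O)CC(C)=O)Cc2c1O
F2 | step 6 | 2-acetyl-3,5-dihydroxy-6,6-dimethylcyclohexa-2,4-dien-1-one | CC(=O)C1=C(O)C=C(O)C(C)(C)C1=O
F3 | step 2 | 1-{3-[(dimethylamino)methyl]-2,4,6-trihydroxy-5-methylphenyl}butan-1-one | CCCC(=O)c1c(O)c(C)c(O)c(CN(C)C)c1O
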